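**Retrosynthetic overview**

1. The flavanone C2–aryl bond is cut last: a chroman-6-ylboronic acid is added to a bis-silylated 5,7-dihydroxychromone by catalyst-controlled asymmetric 1,4-addition, which sets C2 (S).
2. The cis-diol dihydropyran ring is cut at C3–C4. Both carbons are carbinol CH in the target, so each is an aldehyde one oxidation level down: C4 is the formyl carbon of a salicylaldehyde on benzene ring B, and C3 is a non-enolisable aldehyde on the quaternary O–CMe2 carbon C2. The ring is therefore closed by reductive aldehyde–aldehyde (pinacol) coupling.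
3. This makes the diol without an oxidant, so the prenyl olefin can be carried from step 1.
4. The dialdehyde comes from 4-bromophenol by ortho C-prenylation, ortho-formylation, O-alkylation with ethyl 2-bromoisobutyrate and redox adjustment.
5. Ring order: benzene ring B (bought), then the dihydropyran ring (key step), then attachment of the chromanone rings A and C (bought as the chromone).

Key step: step 6

Assumption: in step 6 whichever enantiomer of the aminodiol ligand delivers the (3S,4S)-diol is used. The (S)-diphosphine is taken to give the (2S)-flavanone in step 10 (by analogy with (S)-biaryl diphosphine–rhodium additions to cyclic enones); if that sense proves opposite, the mirror-image ligand is used.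

**Route**

Step 1
Reactants: 1 4-bromophenol; 2 1-bromo-3-methylbut-2-ene (prenyl bromide)
Product: 3 4-bromo-2-(3-methylbut-2-en-1-yl)phenol
Conditions: NaH, toluene, 0 °C; then 2, rt
Reagents that add atoms: none
Why: Sodium phenoxide in a non-polar solvent reacts as a tight ion pair that directs the allylic halide to the ortho carbon (ortho C-alkylation of phenoxides), and the para position is blocked by bromine.

Step 2
Reactants: 3 4-bromo-2-(3-methylbut-2-en-1-yl)phenol
Product: 4 5-bromo-2-hydroxy-3-(3-methylbut-2-en-1-yl)benzaldehyde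
Conditions: MgCl2, Et3N, (CH2O)n, MeCN, reflux; dilute aq. HCl work-up
Reagents that add atoms: paraformaldehyde (as formaldehyde), C=O
Why: Casnati–Skattebøl ortho-formylation: the magnesium phenoxide delivers formaldehyde to the only free ortho position and a second formaldehyde oxidises the benzylic alkoxide by hydride transfer.

Step 3
Reactants: 4 5-bromo-2-hydroxy-3-(3-methylbut-2-en-1-yl)benzaldehyde; 5 ethyl 2-bromo-2-methylpropanoate
Product: 6 ethyl 2-[4-bromo-2-formyl-6-(3-methylbut-2-en-1-yl)phenoxy]-2-methylpropanoate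
Conditions: Cs2CO3, DMF, 60 °C
Reagents that add atoms: none
Why: Williamson-type O-alkylation of the caesium phenoxide at the carbonyl-activated tertiary bromide (the usual aryloxyisobutyrate synthesis); the ester has no α-hydrogen, so no condensation onto the ortho aldehyde can follow.

Step 4
Reactants: 6 ethyl 2-[4-bromo-2-formyl-6-(3-methylbut-2-en-1-yl)phenoxy]-2-methylpropanoate
Product: 7 2-[4-bromo-2-(hydroxymethyl)-6-(3-methylbut-2-en-1-yl)phenoxy]-2-methylpropan-1-ol
Conditions: LiAlH4, THF, 0 °C; aqueous work-up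
Reagents that add atoms: none
Why: Hydride reduction takes ester and aldehyde to the diol, while the aryl bromide and the isolated olefin are inert to LiAlH4 at 0 °C.

Step 5
Reactants: 7 2-[4-bromo-2-(hydroxymethyl)-6-(3-methylbut-2-en-1-yl)phenoxy]-2-methylpropan-1-ol
Product: 8 5-bromo-2-[(2-methyl-1-oxopropan-2-yl)oxy]-3-(3-methylbut-2-en-1-yl)benzaldehyde
Conditions: Dess–Martin periodinane (2.4 equiv), CH2Cl2, 0 °C → rt
Reagents that add atoms: none
Why: Dess–Martin oxidation of both primary alcohols should stop at the dialdehyde, whose aliphatic aldehyde sits on a quaternary carbon and can neither enolise nor eliminate.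

Step 6
Reactants: 8 5-bromo-2-[(2-methyl-1-oxopropan-2-yl)oxy]-3-(3-methylbut-2-en-1-yl)benzaldehyde
Product: 9 (3S,4S)-6-bromo-2,2-dimethyl-8-(3-methylbut-2-en-1-yl)-3,4-dihydro-2H-chromene-3,4-diol
Conditions: SmI2 (2.5 equiv) premixed with C2-symmetric 2,2'-(benzylazanediyl)bis(1-phenylethan-1-ol) (2.5 equiv, recoverable; enantiomer chosen for the configuration of 9), THF, −78 °C, slow addition of dilute 8; aq. NaHCO3
Reagents that add atoms: none
Why: Proposed new method: an enantioselective variant of the SmI2 pinacol cyclisation, in which electron transfer from ligated divalent samarium to the more easily reduced aryl aldehyde gives a ketyl at C4 bound to trivalent samarium, the metal binds the tethered aldehyde oxygen, the C4 radical adds to the C3 carbonyl carbon in a 6-exo-trig closure of the dihydropyran ring, and a second electron transfer gives the samarium diolate that is protonated on work-up. The closest known reaction types are the SmI2 pinacol cyclisation of 1,6-dialdehydes to cis-1,2-diols and the chiral-aminodiol-controlled enantioselective SmI2 ketyl–olefin cyclisation; new here is ligand control of absolute configuration in an aldehyde–aldehyde coupling. The cis relation of the C3 and C4 hydroxyls follows from both oxygens being held on one samarium in the cyclic transition state, and the absolute sense (3S,4S) is set by the C2-symmetric ligand, whose phenyl groups should leave only one of the two mirror-image chelate geometries open. The chemoselectivity needed is secured by the substrate: the aliphatic aldehyde is non-enolisable and sits on a gem-dimethyl carbon that favours ring closure over intermolecular coupling (helped by slow addition), and without HMPA at −78 °C neither the aryl bromide nor the prenyl olefin should be reduced. One operation thus gives the pyran ring, the C3–C4 bond and both carbinol stereocentres at their final oxidation level from an achiral, open-chain dialdehyde.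

Step 7
Reactants: 9 (3S,4S)-6-bromo-2,2-dimethyl-8-(3-methylbut-2-en-1-yl)-3,4-dihydro-2H-chromene-3,4-diol
Product: 10 (3S,4S)-6-bromo-3,4-bis(tert-butyldimethylsilyloxy)-2,2-dimethyl-8-(3-methylbut-2-en-1-yl)-3,4-dihydro-2H-chromene
Conditions: TBSOTf, 2,6-lutidine, CH2Cl2, 0 °C → rt
Reagents that add atoms: tert-butyldimethylsilyl triflate (TBSOTf), CC(C)(C)[Si](C)(C)OS(=O)(=O)C(F)(F)F
Why: The silyl triflate should silylate both the benzylic and the hindered neopentyl-type secondary hydroxyl at oxygen, leaving both stereocentres untouched.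

Step 8
Reactants: 10 (3S,4S)-6-bromo-3,4-bis(tert-butyldimethylsilyloxy)-2,2-dimethyl-8-(3-methylbut-2-en-1-yl)-3,4-dihydro-2H-chromene
Product: 13 [(3S,4S)-3,4-bis(tert-butyldimethylsilyloxy)-2,2-dimethyl-8-(3-methylbut-2-en-1-yl)-3,4-dihydro-2H-chromen-6-yl]boronic acid, via aryllithium 11 (not isolated), via dimethyl arylboronate 12 (not isolated)
Conditions: n-BuLi, THF, −78 °C; B(OMe)3, −78 → 0 °C; sat. aq. NH4Cl
Reagents that add atoms: n-butyllithium, [Li]CCCC (lithium of 11 only); trimethyl borate, COB(OC)OC; water, O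
Why: Bromine–lithium exchange at −78 °C is faster than any deprotonation, the aryllithium is trapped by the borate, and mild hydrolysis gives the boronic acid with the silyl ethers intact.

Step 9
Reactants: 14 5,7-dihydroxy-4H-chromen-4-one
Product: 15 5,7-bis(tert-butyldimethylsilyloxy)-4H-chromen-4-one
Conditions: TBSOTf, 2,6-lutidine, CH2Cl2, 0 °C → rt
Reagents that add atoms: tert-butyldimethylsilyl triflate (TBSOTf), CC(C)(C)[Si](C)(C)OS(=O)(=O)C(F)(F)F
Why: The silyl triflate should silylate both phenols, including the hydrogen-bonded 5-hydroxyl, which would otherwise deactivate the enone and quench the aryl–metal species in step 10.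

Step 10
Reactants: 13 [(3S,4S)-3,4-bis(tert-butyldimethylsilyloxy)-2,2-dimethyl-8-(3-methylbut-2-en-1-yl)-3,4-dihydro-2H-chromen-6-yl]boronic acid; 15 5,7-bis(tert-butyldimethylsilyloxy)-4H-chromen-4-one (1.5 equiv)
Product: 16 (2S)-2-[(3S,4S)-3,4-bis(tert-butyldimethylsilyloxy)-2,2-dimethyl-8-(3-methylbut-2-en-1-yl)-3,4-dihydro-2H-chromen-6-yl]-5,7-bis(tert-butyldimethylsilyloxy)-2,3-dihydro-4H-chromen-4-one
Conditions: [Rh(OH)((S)-MeO-F12-BIPHEP)]2 (cat.; ligand = (S)-2,2'-bis[bis(3,4,5-trifluorophenyl)phosphino]-6,6'-dimethoxybiphenyl), toluene/H2O, 20 °C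
Reagents that add atoms: none
Why: Hayashi–Miyaura asymmetric 1,4-addition: transmetalation gives an aryl–rhodium species that inserts the chromone C2=C3 bond on the face chosen by the chiral diphosphine, which sets C2 as S under catalyst control, and water releases the ketone; the electron-poor ligand allows room temperature, which should suppress 1,2-addition and ring opening of the flavanone.

Step 11
Reactants: 16 (2S)-2-[(3S,4S)-3,4-bis(tert-butyldimethylsilyloxy)-2,2-dimethyl-8-(3-methylbut-2-en-1-yl)-3,4-dihydro-2H-chromen-6-yl]-5,7-bis(tert-butyldimethylsilyloxy)-2,3-dihydro-4H-chromen-4-one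
Product: 17 (2S)-2-[(3S,4S)-3,4-dihydroxy-2,2-dimethyl-8-(3-methylbut-2-en-1-yl)-3,4-dihydro-2H-chromen-6-yl]-5,7-dihydroxy-2,3-dihydro-4H-chromen-4-one (CNP0305950.3)
Conditions: HF·pyridine, pyridine, THF, 0 °C → rt
Reagents that add atoms: none
Why: Fluoride cleaves all four Si–O bonds under mildly acidic, base-free conditions that should leave the flavanone C2 centre (no ring opening), the ortho-alkoxybenzylic C4 carbinol and the prenyl olefin untouched.

**Compound list**

1 | 4-bromophenol | Oc1ccc(Br)cc1 | starting material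
2 | 1-bromo-3-methylbut-2-ene (prenyl bromide) | CC(C)=CCBr | starting material
3 | 4-bromo-2-(3-methylbut-2-en-1-yl)phenol | CC(C)=CCc1cc(Br)ccc1O | intermediate
4 | 5-bromo-2-hydroxy-3-(3-methylbut-2-en-1-yl)benzaldehyde | CC(C)=CCc1cc(Br)cc(C=O)c1O | intermediate
5 | ethyl 2-bromo-2-methylpropanoate | CCOC(=O)C(C)(C)Br | starting material
6 | ethyl 2-[4-bromo-2-formyl-6-(3-methylbut-2-en-1-yl)phenoxy]-2-methylpropanoate | CCOC(=O)C(C)(C)Oc1c(C=O)cc(Br)cc1CC=C(C)C | intermediate
7 | 2-[4-bromo-2-(hydroxymethyl)-6-(3-methylbut-2-en-1-yl)phenoxy]-2-methylpropan-1-ol | CC(C)=CCc1cc(Br)cc(CO)c1OC(C)(C)CO | intermediate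
8 | 5-bromo-2-[(2-methyl-1-oxopropan-2-yl)oxy]-3-(3-methylbut-2-en-1-yl)benzaldehyde | CC(C)=CCc1cc(Br)cc(C=O)c1OC(C)(C)C=O | intermediate
9 | (3S,4S)-6-bromo-2,2-dimethyl-8-(3-methylbut-2-en-1-yl)-3,4-dihydro-2H-chromene-3,4-diol (cis-diol) | CC(C)=CCc1cc(Br)cc2c1OC(C)(C)[C@@H](O)[C@H]2O | intermediate
10 | (3S,4S)-6-bromo-3,4-bis(tert-butyldimethylsilyloxy)-2,2-dimethyl-8-(3-methylbut-2-en-1-yl)-3,4-dihydro-2H-chromene | CC(C)=CCc1cc(Br)cc2c1OC(C)(C)[C@@H](O[Si](C)(C)C(C)(C)C)[C@H]2O[Si](C)(C)C(C)(C)C | intermediate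
11 | aryllithium from 10 (6-lithio compound) | CC(C)=CCc1cc([Li])cc2c1OC(C)(C)[C@@H](O[Si](C)(C)C(C)(C)C)[C@H]2O[Si](C)(C)C(C)(C)C | intermediate
12 | dimethyl arylboronate from 11 | CC(C)=CCc1cc(B(OC)OC)cc2c1OC(C)(C)[C@@H](O[Si](C)(C)C(C)(C)C)[C@H]2O[Si](C)(C)C(C)(C)C | intermediate
13 | [(3S,4S)-3,4-bis(tert-butyldimethylsilyloxy)-2,2-dimethyl-8-(3-methylbut-2-en-1-yl)-3,4-dihydro-2H-chromen-6-yl]boronic acid | CC(C)=CCc1cc(B(O)O)cc2c1OC(C)(C)[C@@H](O[Si](C)(C)C(C)(C)C)[C@H]2O[Si](C)(C)C(C)(C)C | intermediate
14 | 5,7-dihydroxy-4H-chromen-4-one | O=c1ccoc2cc(O)cc(O)c12 | starting material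
15 | 5,7-bis(tert-butyldimethylsilyloxy)-4H-chromen-4-one | O=c1ccoc2cc(O[Si](C)(C)C(C)(C)C)cc(O[Si](C)(C)C(C)(C)C)c12 | intermediate
16 | (2S)-2-[(3S,4S)-3,4-bis(tert-butyldimethylsilyloxy)-2,2-dimethyl-8-(3-methylbut-2-en-1-yl)-3,4-dihydro-2H-chromen-6-yl]-5,7-bis(tert-butyldimethylsilyloxy)-2,3-dihydro-4H-chromen-4-one | CC(C)=CCc1cc([C@@H]2CC(=O)c3c(O[Si](C)(C)C(C)(C)C)cc(O[Si](C)(C)C(C)(C)C)cc3O2)cc2c1OC(C)(C)[C@@H](O[Si](C)(C)C(C)(C)C)[C@H]2O[Si](C)(C)C(C)(C)C | intermediate
17 | (2S)-2-[(3S,4S)-3,4-dihydroxy-2,2-dimethyl-8-(3-methylbut-2-en-1-yl)-3,4-dihydro-2H-chromen-6-yl]-5,7-dihydroxy-2,3-dihydro-4H-chromen-4-one | CC(C)=CCc1cc([C@@H]2CC(=O)c3c(O)cc(O)cc3O2)cc2c1OC(C)(C)[C@@H](O)[C@H]2O | target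

**Step count and risks**

Total step count: 11. Longest linear sequence: 10 (steps 1–8, 10, 11); step 9 prepares the second fragment.

Steps most likely to fail:

1. Step 6 (proposed new method). The transfer of chirality from the ligand may be incomplete if coupling through ligand-free samarium competes, and the ligand hydroxyls may protonate the ketyl and divert it to simple reduction of the aldehyde. Fallback, from 8 back to 9, by known chemistry: the ligand-free SmI2 pinacol cyclisation (THF, −78 °C) should give the cis-diol as a racemate, that is 9 together with its (3R,4R)-enantiomer F1. Acylation with (1S)-(−)-camphanic chloride (DMAP, pyridine, CH2Cl2) should give the diastereomeric bis-camphanates, the (3S,4S)-bis-camphanate F2 and the (3R,4R)-bis-camphanate F3, to be separated by crystallisation or chromatography as is usual for cis-diols of 2,2-dimethylchromans. Saponification of F2 (LiOH, THF/H2O) returns 9.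

2. Step 10. Insertion into the electron-rich, peri-substituted chromone may be slow enough for protodeboronation of 13 to compete, and facial selectivity may be poor or eroded by reversible ring opening of the flavanone. Fallback, from 13 and 15 back to 16: the addition is run with the more active achiral catalyst [Rh(OH)(cod)]2 (dioxane/H2O), which should give 16 mixed with its (2R)-epimer F4. Asymmetric transfer hydrogenation under kinetic-resolution conditions (RuCl(p-cymene)[TsDPEN] in the antipode that matches the (2R)-ketone, HCO2H/Et3N, EtOAc) should then reduce F4 to the cis-flavan-4-ol F5 and leave 16, which is separated by chromatography.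

3. Step 3. Loss of HBr from the tertiary bromide may outrun substitution at the doubly flanked, formyl-deactivated phenoxide. Fallback, from 4 back to 7: 2-bromo-2-methylpropanoic acid with powdered NaOH in THF should generate the α-lactone 3,3-dimethyloxiran-2-one F6 in the flask, a small planar electrophile that the hindered phenoxide opens at the tertiary carbon to give 2-[4-bromo-2-formyl-6-(3-methylbut-2-en-1-yl)phenoxy]-2-methylpropanoic acid F7. LiAlH4 (THF, 0 °C → rt) then reduces acid and aldehyde together to diol 7.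

**Further compounds**

F1 | step 6 | (3R,4R)-6-bromo-2,2-dimethyl-8-(3-methylbut-2-en-1-yl)-3,4-dihydro-2H-chromene-3,4-diol (enantiomer of 9) | CC(C)=CCc1cc(Br)cc2c1OC(C)(C)[C@H](O)[C@@H]2O
F2 | step 6 | (3S,4S)-bis-[(1S)-camphanate] of 9 | CC(C)=CCc1cc(Br)cc2c1OC(C)(C)[C@@H](OC(=O)[C@@]13CC[C@@](C)(C(=O)O1)C3(C)C)[C@H]2OC(=O)[C@@]14CC[C@@](C)(C(=O)O1)C4(C)C
F3 | step 6 | (3R,4R)-bis-[(1S)-camphanate] of F1 | CC(C)=CCc1cc(Br)cc2c1OC(C)(C)[C@H](OC(=O)[C@@]13CC[C@@](C)(C(=O)O1)C3(C)C)[C@@H]2OC(=O)[C@@]14CC[C@@](C)(C(=O)O1)C4(C)C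
F4 | step 10 | (2R)-epimer of 16 | CC(C)=CCc1cc([C@H]2CC(=O)c3c(O[Si](C)(C)C(C)(C)C)cc(O[Si](C)(C)C(C)(C)C)cc3O2)cc2c1OC(C)(C)[C@@H](O[Si](C)(C)C(C)(C)C)[C@H]2O[Si](C)(C)C(C)(C)C
F5 | step 10 | (2R,4R)-cis-flavan-4-ol from F4 | CC(C)=CCc1cc([C@H]2C[C@@H](O)c3c(O[Si](C)(C)C(C)(C)C)cc(O[Si](C)(C)C(C)(C)C)cc3O2)cc2c1OC(C)(C)[C@@H](O[Si](C)(C)C(C)(C)C)[C@H]2O[Si](C)(C)C(C)(C)C
F6 | step 3 | 3,3-dimethyloxiran-2-one (α-lactone, formed in the flask) | CC1(C)OC1=O
F7 | step 3 | 2-[4-bromo-2-formyl-6-(3-methylbut-2-en-1-yl)phenoxy]-2-methylpropanoic acid | CC(C)=CCc1cc(Br)cc(C=O)c1OC(C)(C)C(O)=O
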